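## Structural features

The target (20) is a 1H-isochromen-1-one: benzo ring A is fused through C4a and C8a to an enol-lactone ring (ring C: C1 carbonyl, O2, C3 bearing an n-pentyl chain, C4–H). Ring A carries a free hydroxyl at C6 and, at C8, peri to the lactone carbonyl, an aryloxy group. The aryl group is ring B, whose ether carbon C1' is flanked by a free hydroxyl at C2' and an n-pentyl chain at C6', with a methoxy group at C4'. There is no stereocentre, so no stereocentres stand next to each other and the problems are regiochemistry and chemoselectivity. The fragile parts are the enol lactone (opened by hydroxide or alkoxide, reducible at C3=C4), the two free phenols and the very electron-rich ring B, which is prone to electrophilic substitution and oxidation. The real difficulty is the ether C8–O–C1': ring B is substituted at both ortho positions and ring A next to the carboxyl carbon, so direct aryl–oxygen coupling is hindered on both sides, and three phenolic oxygens must end up different (C6–OH, C2'–OH, C4'–OMe). The key step uses the fact that C2' to C6' of ring B, with oxygen at C2', methoxy at C4' and pentyl at C6', correspond atom for atom to C2–C6 of 4-methoxy-6-pentylpyran-2-one, so only C1' is lacking and can be brought in as a carbon already bonded to the ether oxygen. Ring A, with its carboxyl carbon between two ortho substituents that are both meta to the C6 oxygen, has the pattern of a 5-substituted resorcinol carboxylated at C4.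

## Logic of the disconnections

20 ⇒ 19. The O–CH2Ph bond on the C6 oxygen is cut. A benzyl ether keeps this phenol distinct from the C2' hydroxyl and the C4' methyl ether throughout. The forward step must cleave it without touching the unchelated methyl ether, the diaryl ether or the enol lactone, and without letting the benzyl cation alkylate ring B.

19 ⇒ 18. The O2–C3 bond of the lactone ring is cut, which leaves an ortho-alkynyl benzoate ester. Ring C then arises by cycloisomerisation with no change in oxidation level. The forward step must close 6-endo on the alkyne carbon that bears the pentyl chain and shed the ester alkyl group.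

18 ⇒ 16 + 17. The C4a–C4 bond (aryl–alkynyl) is cut. This brings in C3, C4 and the pentyl chain as one purchasable piece. The forward coupling must insert into a hindered aryl bromide beside an ester in the presence of a free phenol.

16 ⇒ 15. The ester O–CH3 bond is cut. The methyl ester is wanted for the coupling and cyclisation but not during the ring synthesis, so it is made only here. The forward step must alkylate a hindered carboxylate and leave the C2' phenol alone.

15 ⇒ 7 + 11. The bonds C1'–C2' and C1'–C6' are cut, which removes the whole of ring B and leaves the ether oxygen on a simple sp3 carbon. This avoids any hindered aryl–oxygen coupling and fixes the methoxy at C4', the hydroxyl at C2' and the pentyl at C6' by the constitution of 11. The connectivity of 7, 11, 15 and 16 was checked atom by atom and is consistent; what needs correcting is the design of the precursor. A methyl ester at the benzoate carbon would lie where the enolate carbon reaches it through a five-membered ring, inviting Dieckmann closure to a 3-hydroxybenzofuran-2-carboxylate. The benzoate carbon is therefore carried as the free acid, which becomes an inert lithium carboxylate; the skeleton of 7 is otherwise unchanged. The forward step demands enolate formation with a silylamide base that cannot metalate the ring next to bromine, attack at the lactone carbonyl and not at C6 or C4 of 11, and aldol closure before acid is added.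

11 ⇒ 8 + 9. The bond between the first and second carbon of the pentyl chain is cut. This reduces the pyranone to a purchasable methyl compound and a primary iodide. The forward step needs lateral deprotonation and alkylation at the terminal carbon of the extended enolate.

7 ⇒ 6. No skeletal bond is cut; the carboxyl C–OH bond is traced back to the formyl C–H bond. The oxidation is placed after the O-alkylation because a carboxylate would compete with the phenoxide for 5. The forward step must oxidise without chlorinating the ring or cleaving the tert-butyl ester.

6 ⇒ 4 + 5. The O–CH2 bond is cut. The future C1' is attached to the chelated phenol oxygen by SN2 chemistry with a primary bromide. The forward step must avoid base-induced aldol closure between the new methylene and the formyl group.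

4 ⇒ 3. The O–CH2Ph bond on the oxygen para to the formyl group is cut. The forward step relies on the higher acidity and freedom from hydrogen bonding of this hydroxyl for mono-alkylation.

3 ⇒ 1. The C–C bond to the formyl carbon is cut. This leads back to a purchasable symmetrical resorcinol in which the position para to one hydroxyl and ortho to bromine is the most nucleophilic. The forward step must formylate there and not between the two hydroxyls.

## Other disconnections considered

Alternative 1: Ring B is cut at C1'–C6' and C2'–C3'. The isocoumarin would be completed first and its C8 phenol alkylated to the aryloxymalonate A1. With KOtBu the anion of A1 would add to the β-carbon of enone A2 (future C6'), and the methyl ketone enolate would close on one malonate ester (Michael addition, then Claisen closure) to give the cyclohexane-1,3-dione A3.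
- In favour: A2 is purchasable, the annulation is the classical route to 5-alkylresorcinol precursors, it needs only an alkoxide at ambient temperature, and the ether oxygen is again attached by alkylation of a phenol. On that last point it is the equal of the chosen plan; on the availability of the ring-B partner and the ease of the conditions it is the better.
- Against, structure: A3 is one oxidation level below a resorcinol and its two ring oxygens are not differentiated. Ester removal, dehydrogenation and a regioselective methylation at the C4' oxygen would still be needed on a substrate that carries the base-sensitive enol lactone.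
- Against, mechanism: the nucleophile is a fully substituted malonate carbanion that must form a quaternary centre next to the pentyl-bearing carbon, so retro-Michael reaction is to be feared. The lactone carbonyl of A1 lies within reach of that carbanion through a five-membered transition state, and alkoxide can open the enol lactone.
- Step economy: three or more operations after the annulation, against none for ring B in the chosen plan, where the pyranone brings the right oxidation level and the methyl ether with it.

Alternative 2: Ring A is cut at C4a–C4 and C8a–C1. CsF would release the aryne from silyl triflate A4. The carbanion of malonate A5 would add at the aryne carbon remote from fluorine (future C4a), and the aryl anion next to fluorine (future C8a) would take over one ester group through a four-membered intermediate, giving homophthalate A6. The fluorine would then be displaced by the ring-B phenol A7, and the homophthalate acylated with a hexanoyl donor and closed to the isocoumarin.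
- In favour: ring A and both carbon substituents arise in one step with the regiochemistry set by fluorine. The ether is made by nucleophilic aromatic substitution ortho to an ester, a reaction type with far more precedent than the chosen key step; on the reliability of the C–O bond-forming reaction it is the better plan.
- Against, structure: ring B must be made separately as A7, which needs its own multistep synthesis with two adjacent oxygens differentiated, and A4 also takes several steps.
- Against, mechanism: A7 is a phenoxide hindered at both ortho positions. A6 has an acidic benzylic CH2 that would be deprotonated under the substitution conditions and deactivate the ring. In the insertion, simple protonation of the aryl anion competes with acyl transfer.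
- Step economy: the two building blocks, the substitution, the acylation and cyclisation and two deprotections come to clearly more than ten steps. The two plans are equal in needing no metal-catalysed aryl–oxygen coupling.

Alternative 3: Ring A is cut at C4a–C8a and the lactone at C1–O2. NaOMe would open the aryloxypyranone A8 to a polyketo ester. The carbon that becomes C8a would close by aldol condensation on the ketone that becomes C4a, ring A would aromatise with the C6 hydroxyl free, and the enol oxygen at C3 would acylate C1 to give isocoumarin A9; the benzyl group on the C2' oxygen is then removed.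
- In favour: ring A and the lactone ring form in one operation without palladium or gold, and the C6 hydroxyl needs no protecting group; on both points it is the better plan. The ether bond of A8 would be made by addition–elimination of A7 on a 4-sulfonyloxypyranone, which is easier than substitution on an arene.
- Against, structure: ring B is again needed as preformed A7, and the 2,4-dioxononyl chain must be built by dianion chemistry on a sensitive pyranone.
- Against, mechanism: the polyketo chain has several modes of closure (Claisen closure on the ester to an acylresorcinol, oxygen closure of the triketone to a γ-pyranone). The nucleophilic carbon is the α-carbon of a β-aryloxy enoate and reacts only after γ-deprotonation. Methoxide can displace the aryloxide from the vinylogous ester position, which would destroy the ether.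
- Step economy: roughly equal to the chosen route once A7 is counted, but the regiochemistry is left to the folding of an open chain, whereas the chosen plan fixes it by the ring of the pyranone.

Key step: step 6

Assumption: 4-methoxy-6-methyl-2H-pyran-2-one (8) is taken to be purchasable; in the ring-opened intermediate 13 the chain carbons C2' and C5' stay cis across the enol ether double bond, which corresponds to the descriptor 4E.

## Route

Step 1
Reactants: 1 5-bromobenzene-1,3-diol
Product: 3 2-bromo-4,6-dihydroxybenzaldehyde, via aryl iminium chloride 2 (not isolated)
Conditions: POCl3, DMF, MeCN, 0 °C → rt; then H2O, 50 °C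
Reagents that add atoms: N,N-dimethylformamide `CN(C)C=O`; water `O`
Why: Vilsmeier–Haack formylation; the chloroiminium ion should attack C4 (equivalent to C6), para to one hydroxyl and ortho to the other, and water hydrolyses iminium salt 2 to the aldehyde. Attack between the two hydroxyls is the expected minor pathway, and that isomer would be removed by crystallisation or chromatography.

Step 2
Reactants: 3 2-bromo-4,6-dihydroxybenzaldehyde
Product: 4 4-(benzyloxy)-2-bromo-6-hydroxybenzaldehyde
Conditions: BnBr (1.05 equiv), NaHCO3, MeCN, 60 °C
Reagents that add atoms: benzyl bromide `BrCc1ccccc1`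
Why: Williamson ether synthesis under weak base; the hydroxyl para to the formyl group is the more acidic and is not held in the hydrogen bond to the carbonyl, so one equivalent of benzyl bromide should alkylate it alone.

Step 3
Reactants: 4 4-(benzyloxy)-2-bromo-6-hydroxybenzaldehyde; 5 tert-butyl bromoacetate
Product: 6 tert-butyl 2-[5-(benzyloxy)-3-bromo-2-formylphenoxy]acetate
Conditions: K2CO3, DMF, rt
Reagents that add atoms: none
Why: Williamson alkylation of the chelated phenol with a reactive primary α-bromo ester in a dipolar aprotic solvent; at room temperature carbonate is too weak to enolise the tert-butyl ester, so aldol closure to a benzofuran should not compete. The future C1' is thereby bonded to the ether oxygen by SN2 chemistry.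

Step 4
Reactants: 6 tert-butyl 2-[5-(benzyloxy)-3-bromo-2-formylphenoxy]acetate
Product: 7 4-(benzyloxy)-2-bromo-6-(2-tert-butoxy-2-oxoethoxy)benzoic acid
Conditions: NaClO2, NaH2PO4, 2-methylbut-2-ene, t-BuOH/THF/H2O, 0 °C → rt
Reagents that add atoms: sodium chlorite `[Na+].[O-]Cl=O`
Why: Pinnick oxidation of the aldehyde in a buffered medium; 2-methylbut-2-ene traps hypochlorous acid so the electron-rich ring is not chlorinated, and the tert-butyl ester, benzyl ether and aryl bromide are inert.

Step 5
Reactants: 8 4-methoxy-6-methyl-2H-pyran-2-one; 9 1-iodobutane
Product: 11 4-methoxy-6-pentyl-2H-pyran-2-one, via lithium trienolate 10 (not isolated)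
Conditions: LiN(iPr)2 (commercial solution), THF, −78 °C; then 9, DMPU, −78 → −20 °C
Reagents that add atoms: none
Why: Lateral (vinylogous) deprotonation of the C6 methyl group gives the extended enolate 10, which should be alkylated at its terminal carbon by the primary iodide in an SN2 reaction assisted by DMPU.

Step 6
Reactants: 7 4-(benzyloxy)-2-bromo-6-(2-tert-butoxy-2-oxoethoxy)benzoic acid; 11 4-methoxy-6-pentyl-2H-pyran-2-one
Product: 15 4-(benzyloxy)-2-bromo-6-(2-hydroxy-4-methoxy-6-pentylphenoxy)benzoic acid, via dilithium enolate 12 (not isolated), via ring-opened keto ester 13 (not isolated), via cyclohexenone aldol adduct 14 (not isolated)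
Conditions: LiN(SiMe3)2 (2.1 equiv), THF, −78 °C; 11 (1.3 equiv), −78 °C → rt; 1 M HCl quench; then TFA/CH2Cl2, rt
Reagents that add atoms: none
Why: Two equivalents of LiN(SiMe3)2 convert 7 into 12, in which the benzoate carbon is an unreactive lithium carboxylate and the tert-butyl ester a hard lithium enolate; this base is too weak to metalate the ring next to bromine. The enolate carbon (C1') should add to the lactone carbonyl of 11 (Claisen acylation, C1'–C2'); the ring opens to the enolate of the C6' ketone, and proton transfer from the doubly activated C1'–H gives 13 with C2' and C5' still on the same side of the enol ether double bond. The stabilised C1' carbanion then closes on the C6' ketone (6-exo-trig aldol, C1'–C6') to give 14; the stereocentres at C1' and C6' are transient and need no control. TFA cleaves the tert-butyl ester, and the β-keto acid loses CO2 and water, leaving ring B aromatic with the former lactone carbonyl as the free C2' hydroxyl, the enol ether as the C4' methoxy and the pentyl at C6'. The closest known reaction type is the opening of 4-methoxypyran-2-ones at the carbonyl carbon by lithium carbanions followed by intramolecular condensation to a benzenoid ring, as in biomimetic syntheses of polyketide aromatics; here the carbanion is an α-aryloxy ester enolate. The selectivity needed is attack at the carbonyl carbon and not at C6 or C4, which the hard lithium enolate, the alkyl group at C6 and the donor methoxy at C4 favour; after that the substitution pattern of ring B is fixed by the pyranone. The tert-butyl ester suppresses self-condensation of the enolate and allows the extra carbon to be lost without trace.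

Step 7
Reactants: 15 4-(benzyloxy)-2-bromo-6-(2-hydroxy-4-methoxy-6-pentylphenoxy)benzoic acid
Product: 16 methyl 4-(benzyloxy)-2-bromo-6-(2-hydroxy-4-methoxy-6-pentylphenoxy)benzoate
Conditions: MeI, KHCO3, DMF, rt
Reagents that add atoms: iodomethane `CI`
Why: SN2 O-alkylation of the carboxylate, since Fischer esterification is not an option for a 2,6-disubstituted benzoic acid; hydrogen carbonate does not deprotonate the C2' phenol to a useful extent, so the phenol and the aryl bromide should be untouched.

Step 8
Reactants: 16 methyl 4-(benzyloxy)-2-bromo-6-(2-hydroxy-4-methoxy-6-pentylphenoxy)benzoate; 17 hept-1-yne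
Product: 18 methyl 4-(benzyloxy)-2-(hept-1-yn-1-yl)-6-(2-hydroxy-4-methoxy-6-pentylphenoxy)benzoate
Conditions: PdCl2(PPh3)2 (cat.), CuI (cat.), Et3N, DMF, 70 °C
Reagents that add atoms: none
Why: Sonogashira coupling; oxidative addition of zerovalent palladium into the C–Br bond is helped by the ortho ester and not retarded by the two oxygens, which are meta to bromine. The free phenol, the ester and the benzyl ether are tolerated under amine base.

Step 9
Reactants: 18 methyl 4-(benzyloxy)-2-(hept-1-yn-1-yl)-6-(2-hydroxy-4-methoxy-6-pentylphenoxy)benzoate
Product: 19 6-(benzyloxy)-8-(2-hydroxy-4-methoxy-6-pentylphenoxy)-3-pentyl-1H-isochromen-1-one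
Conditions: AuCl3 (cat.), wet MeCN, 50 °C
Reagents that add atoms: water `O`
Why: Gold-catalysed cycloisomerisation; the ester carbonyl oxygen adds to the alkyne activated by trivalent gold at the pentyl-bearing carbon (6-endo-dig), and protodeauration gives a 1-methoxyisochromenylium ion. Water hydrolyses this ion at C1 with loss of methanol, so the lactone carbonyl oxygen comes from water.

Step 10
Reactants: 19 6-(benzyloxy)-8-(2-hydroxy-4-methoxy-6-pentylphenoxy)-3-pentyl-1H-isochromen-1-one
Product: 20 6-hydroxy-8-(2-hydroxy-4-methoxy-6-pentylphenoxy)-3-pentyl-1H-isochromen-1-one
Conditions: BCl3, pentamethylbenzene, CH2Cl2, −78 °C; then H2O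
Reagents that add atoms: none
Why: Lewis-acid debenzylation; BCl3 at low temperature cleaves the benzyl aryl ether, and pentamethylbenzene captures the benzyl cation before it can alkylate ring B. The unchelated C4' methyl ether, the diaryl ether and the enol lactone should survive at −78 °C.

## Compound list

1 | 5-bromobenzene-1,3-diol | `Oc1cc(O)cc(Br)c1` | starting material
2 | [(2-bromo-4,6-dihydroxyphenyl)methylidene]dimethylammonium chloride | `C[N+](C)=Cc1c(O)cc(O)cc1Br.[Cl-]` | intermediate (not isolated)
3 | 2-bromo-4,6-dihydroxybenzaldehyde | `O=Cc1c(O)cc(O)cc1Br` | intermediate
4 | 4-(benzyloxy)-2-bromo-6-hydroxybenzaldehyde | `O=Cc1c(O)cc(OCc2ccccc2)cc1Br` | intermediate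
5 | tert-butyl bromoacetate | `CC(C)(C)OC(=O)CBr` | starting material
6 | tert-butyl 2-[5-(benzyloxy)-3-bromo-2-formylphenoxy]acetate | `CC(C)(C)OC(=O)COc1cc(OCc2ccccc2)cc(Br)c1C=O` | intermediate
7 | 4-(benzyloxy)-2-bromo-6-(2-tert-butoxy-2-oxoethoxy)benzoic acid | `CC(C)(C)OC(=O)COc1cc(OCc2ccccc2)cc(Br)c1C(=O)O` | intermediate
8 | 4-methoxy-6-methyl-2H-pyran-2-one | `Cc1cc(OC)cc(=O)o1` | starting material
9 | 1-iodobutane | `CCCCI` | starting material
10 | lithium 4-methoxy-6-methylidene-6H-pyran-2-olate (laterally lithiated 8) | `[Li]OC1=CC(OC)=CC(=C)O1` | intermediate (not isolated)
11 | 4-methoxy-6-pentyl-2H-pyran-2-one | `CCCCCc1cc(OC)cc(=O)o1` | intermediate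
12 | dilithium salt of 7 (lithium carboxylate and lithium ester enolate) | `[Li]OC(=COc1cc(OCc2ccccc2)cc(Br)c1C(=O)O[Li])OC(C)(C)C` | intermediate (not isolated)
13 | 4-(benzyloxy)-2-bromo-6-{[(4E)-1-tert-butoxy-5-methoxy-1,3,7-trioxododec-4-en-2-yl]oxy}benzoic acid (racemic; present as its lithium salt, shown in neutral form) | `CCCCCC(=O)C/C(OC)=C\C(=O)C(Oc1cc(OCc2ccccc2)cc(Br)c1C(=O)O)C(=O)OC(C)(C)C` | intermediate (not isolated)
14 | 4-(benzyloxy)-2-bromo-6-{[1-(tert-butoxycarbonyl)-6-hydroxy-4-methoxy-2-oxo-6-pentylcyclohex-3-en-1-yl]oxy}benzoic acid (mixture of diastereomers; present as its lithium salt, shown in neutral form) | `CCCCCC1(O)CC(OC)=CC(=O)C1(Oc1cc(OCc2ccccc2)cc(Br)c1C(=O)O)C(=O)OC(C)(C)C` | intermediate (not isolated)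
15 | 4-(benzyloxy)-2-bromo-6-(2-hydroxy-4-methoxy-6-pentylphenoxy)benzoic acid | `CCCCCc1cc(OC)cc(O)c1Oc1cc(OCc2ccccc2)cc(Br)c1C(=O)O` | intermediate
16 | methyl 4-(benzyloxy)-2-bromo-6-(2-hydroxy-4-methoxy-6-pentylphenoxy)benzoate | `COC(=O)c1c(Br)cc(OCc2ccccc2)cc1Oc1c(O)cc(OC)cc1CCCCC` | intermediate
17 | hept-1-yne | `CCCCCC#C` | starting material
18 | methyl 4-(benzyloxy)-2-(hept-1-yn-1-yl)-6-(2-hydroxy-4-methoxy-6-pentylphenoxy)benzoate | `CCCCCC#Cc1cc(OCc2ccccc2)cc(Oc2c(O)cc(OC)cc2CCCCC)c1C(=O)OC` | intermediate
19 | 6-(benzyloxy)-8-(2-hydroxy-4-methoxy-6-pentylphenoxy)-3-pentyl-1H-isochromen-1-one | `CCCCCc1cc2cc(OCc3ccccc3)cc(Oc3c(O)cc(OC)cc3CCCCC)c2c(=O)o1` | intermediate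
20 | 6-hydroxy-8-(2-hydroxy-4-methoxy-6-pentylphenoxy)-3-pentyl-1H-isochromen-1-one | `CCCCCc1cc2cc(O)cc(Oc3c(O)cc(OC)cc3CCCCC)c2c(=O)o1` | target

## Step count and least certain steps

Total step count: 10. Longest linear sequence: 9 steps (steps 1, 2, 3, 4, 6, 7, 8, 9, 10, from 1 to 20); step 5 is a one-step branch to 11.

Step 6 (key step). What may go wrong: proton transfer from the lateral CH2 of 11 to the enolate of 12 in place of carbonyl addition; addition at C6 or C4 of the pyranone; an aldol closure that lags, so that the open chain recloses through oxygen to a γ-pyranone once acid is added; and tert-butylation of the newly formed ring B during the acid stage. Fallback (sets out from 4, returns at 16): the ether is made by nucleophilic aromatic substitution and the C2' hydroxyl by Dakin-type oxidation. Pinnick oxidation of 4 gives 4-(benzyloxy)-2-bromo-6-hydroxybenzoic acid F1, and MeI/KHCO3 gives methyl 4-(benzyloxy)-2-bromo-6-hydroxybenzoate F2. For ring B, purchasable 2-bromo-1-fluoro-4-methoxybenzene is coupled with C5H11ZnBr (PdCl2(dppf), Negishi coupling) to give 1-fluoro-4-methoxy-2-pentylbenzene F3. This is metalated next to fluorine (n-BuLi/KOtBu, THF, −78 °C) and formylated with DMF to give 2-fluoro-5-methoxy-3-pentylbenzaldehyde F4. The phenoxide of F2 displaces the fluoride of F4, activated by the ortho formyl group (Cs2CO3, DMSO, 110 °C), to give methyl 4-(benzyloxy)-2-bromo-6-(2-formyl-4-methoxy-6-pentylphenoxy)benzoate F5. Baeyer–Villiger oxidation with mCPBA gives methyl 4-(benzyloxy)-2-bromo-6-[2-(formyloxy)-4-methoxy-6-pentylphenoxy]benzoate F6, and methanolysis (KHCO3, MeOH) gives 16. This is longer, and the substitution is hindered and only moderately activated, which is why it is the reserve and not the plan.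

Step 5. What may go wrong: competing metalation at C3 of the ring, and dialkylation or alkylation at a ring carbon of the extended enolate. Fallback (sets out from 8, returns at 11): aldol addition of the same anion 10 to butanal gives 6-(2-hydroxypentyl)-4-methoxy-2H-pyran-2-one F7 (racemic). Dehydration (TsOH, toluene, reflux) gives 4-methoxy-6-[(1E)-pent-1-en-1-yl]-2H-pyran-2-one F8, and hydrogenation of the side-chain double bond (H2, Pd/C, EtOAc, one equivalent of hydrogen) gives 11.

Step 9. What may go wrong: 5-exo closure to an alkylidenephthalide, hydration of the alkyne, or slow turnover because the phenol and ring B bind or reduce the gold catalyst; in step 8 before it, slow oxidative addition into the hindered bromide. Fallback (sets out from 15, returns at 19, replacing steps 7 to 9): a Hurtley-type coupling. Tridecane-6,8-dione F9 is made by Claisen condensation of heptan-2-one with ethyl hexanoate (NaH, THF). With CuI and K3PO4 in DMF at 100 °C, copper-catalysed arylation of F9 by the ortho-bromobenzoic acid 15 at the central carbon is followed by retro-Claisen loss of hexanoate to give 4-(benzyloxy)-2-(2-hydroxy-4-methoxy-6-pentylphenoxy)-6-(2-oxoheptyl)benzoic acid F10 (not isolated), whose cyclodehydration gives 19. The ring oxygen is then bonded to C3 by carbonyl chemistry, so 5-exo closure is excluded.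

Step 1. What may go wrong: formylation between the two hydroxyls, O-formylation, and low conversion of the bromine-deactivated free resorcinol. Fallback (sets out from 1, returns at 3): methylation of 1 (Me2SO4, K2CO3, acetone) gives 1-bromo-3,5-dimethoxybenzene F11. Vilsmeier–Haack formylation gives 2-bromo-4,6-dimethoxybenzaldehyde F12, the position between the two methoxy groups being shielded, and cleavage of both methyl ethers with BBr3 in CH2Cl2 gives 3.

## Further compounds

F1 | step 6 | 4-(benzyloxy)-2-bromo-6-hydroxybenzoic acid | `OC(=O)c1c(O)cc(OCc2ccccc2)cc1Br`
F2 | step 6 | methyl 4-(benzyloxy)-2-bromo-6-hydroxybenzoate | `COC(=O)c1c(O)cc(OCc2ccccc2)cc1Br`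
F3 | step 6 | 1-fluoro-4-methoxy-2-pentylbenzene | `CCCCCc1cc(OC)ccc1F`
F4 | step 6 | 2-fluoro-5-methoxy-3-pentylbenzaldehyde | `CCCCCc1cc(OC)cc(C=O)c1F`
F5 | step 6 | methyl 4-(benzyloxy)-2-bromo-6-(2-formyl-4-methoxy-6-pentylphenoxy)benzoate | `COC(=O)c1c(Br)cc(OCc2ccccc2)cc1Oc1c(C=O)cc(OC)cc1CCCCC`
F6 | step 6 | methyl 4-(benzyloxy)-2-bromo-6-[2-(formyloxy)-4-methoxy-6-pentylphenoxy]benzoate | `COC(=O)c1c(Br)cc(OCc2ccccc2)cc1Oc1c(OC=O)cc(OC)cc1CCCCC`
F7 | step 5 | 6-(2-hydroxypentyl)-4-methoxy-2H-pyran-2-one (racemic) | `CCCC(O)Cc1cc(OC)cc(=O)o1`
F8 | step 5 | 4-methoxy-6-[(1E)-pent-1-en-1-yl]-2H-pyran-2-one | `CCC/C=C/c1cc(OC)cc(=O)o1`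
F9 | step 9 | tridecane-6,8-dione | `CCCCCC(=O)CC(=O)CCCCC`
F10 | step 9 | 4-(benzyloxy)-2-(2-hydroxy-4-methoxy-6-pentylphenoxy)-6-(2-oxoheptyl)benzoic acid | `CCCCCC(=O)Cc1cc(OCc2ccccc2)cc(Oc2c(O)cc(OC)cc2CCCCC)c1C(=O)O`
F11 | step 1 | 1-bromo-3,5-dimethoxybenzene | `COc1cc(OC)cc(Br)c1`
F12 | step 1 | 2-bromo-4,6-dimethoxybenzaldehyde | `COc1cc(OC)c(C=O)c(Br)c1`
A1 | alternative 1 | dimethyl 2-{[6-(benzyloxy)-1-oxo-3-pentyl-1H-isochromen-8-yl]oxy}propanedioate | `COC(=O)C(Oc1cc(OCc2ccccc2)cc2cc(CCCCC)oc(=O)c12)C(=O)OC`
A2 | alternative 1 | (3E)-non-3-en-2-one | `CCCCC/C=C/C(C)=O`
A3 | alternative 1 | methyl 1-{[6-(benzyloxy)-1-oxo-3-pentyl-1H-isochromen-8-yl]oxy}-2,4-dioxo-6-pentylcyclohexane-1-carboxylate (mixture of diastereomers) | `COC(=O)C1(Oc2cc(OCc3ccccc3)cc3cc(CCCCC)oc(=O)c23)C(CCCCC)CC(=O)CC1=O`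
A4 | alternative 2 | 5-(benzyloxy)-3-fluoro-2-(trimethylsilyl)phenyl trifluoromethanesulfonate | `C[Si](C)(C)c1c(F)cc(OCc2ccccc2)cc1OS(=O)(=O)C(F)(F)F`
A5 | alternative 2 | dimethyl propanedioate | `COC(=O)CC(=O)OC`
A6 | alternative 2 | methyl 4-(benzyloxy)-2-fluoro-6-(2-methoxy-2-oxoethyl)benzoate | `COC(=O)Cc1cc(OCc2ccccc2)cc(F)c1C(=O)OC`
A7 | alternative 2 | 2-(benzyloxy)-4-methoxy-6-pentylphenol | `CCCCCc1cc(OC)cc(OCc2ccccc2)c1O`
A8 | alternative 3 | 4-[2-(benzyloxy)-4-methoxy-6-pentylphenoxy]-6-(2,4-dioxononyl)-2H-pyran-2-one | `CCCCCC(=O)CC(=O)Cc1cc(Oc2c(OCc3ccccc3)cc(OC)cc2CCCCC)cc(=O)o1`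
A9 | alternative 3 | 8-[2-(benzyloxy)-4-methoxy-6-pentylphenoxy]-6-hydroxy-3-pentyl-1H-isochromen-1-one | `CCCCCc1cc2cc(O)cc(Oc3c(OCc4ccccc4)cc(OC)cc3CCCCC)c2c(=O)o1`
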